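(Readings and results are simulated from invented constants; noise was put on by code.)

More second substrate looks like a push towards target, but the runs read the reverse: at 10.0 d target stands at 19% with 13 mM charged on Wednesday and at 10% with 32 mM charged on Thursday.

| setting | Wednesday's | Thursday's | oak | ash |
|---|---|---|---|---|
| starting material | 10 mM | 10 mM | 10 mM | 10 mM |
| second substrate | 13 mM | 32 mM | 10.0 mM | 20.0 mM |
| free catalyst | 50 µM | 50 µM | 50 µM | 50 µM |
| remark | run made earlier | run made earlier |  |  |
| time |  |  | 10 d | 10 d |

| run | time / d | catalyst intermediate A / % | target / % | starting material / % |
|---|---|---|---|---|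
| Wednesday's | 0.833 | 0 | 5 | 36 |
| Wednesday's | 1.25 | 0 | 5 | 27 |
| Wednesday's | 2.00 | 0 | 11 | 18 |
| Wednesday's | 4.00 | 0 | 14 | 7 |
| Wednesday's | 6.00 | 0 | 13 | 6 |
| Wednesday's | 10.0 | 0 | 19 | 0 |
| Thursday's | 0.625 | 0 | 3 | 44 |
| Thursday's | 2.08 | 1 | 4 | 21 |
| Thursday's | 4.00 | 1 | 4 | 5 |
| Thursday's | 5.00 | 0 | 8 | 9 |
| Thursday's | 8.00 | 1 | 7 | 8 |
| Thursday's | 10.0 | 2 | 10 | 5 |

(scatter of a reading: 1.5 percentage points)

- which of these there is most of at the end, counted by the starting material in it, oak (starting material / target / catalyst intermediate A)
- which of these there is most of at the end, counted by the starting material in it, ash (starting material / target / catalyst intermediate A)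
- how much there is at the end of the one of these that leads, in percent of the starting material charged: oak
- how much there is at the end of the one of these that leads, in percent of the starting material charged: ash



With 10 mM of starting material, 50 µM of free catalyst and 10 d held, take the end target as a ceiling divided by one plus the charged [second substrate] over a constant. That constant is the halving charge, the [second substrate] at which the end target is half the ceiling. The two end readings give a halving charge of 8.11 mM and a ceiling of 49.5%, both read through a scatter of 1.5 percentage points. This reckoning gives oak 22.1% of target and ash 14.3%. Starting material reads 0% and 5% at 10.0 d in the two runs, and catalyst intermediate A cannot pass 0.500% of the starting material charged with the whole catalyst bound, so target should lead in both flasks.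

The forecast, from a fit of its own, names target for oak at 22% and target for ash at 14%, noting that “More second substrate lowers the target”.

The flask gives target in the lead in oak at 21.0% and target in the lead in ash at 14.9%, with starting material at 0.686% and 1.89%. The reckoning stands 1.1 points high for oak and 0.60 points low for ash.

    starting material + free catalyst ⇌ catalyst intermediate A (K = 490 /M, k = 950 /M/h)
    catalyst intermediate A → free catalyst + target (k = 1.80 /h)
    second substrate + free catalyst ⇌ catalyst intermediate B (K = 3800 /M, k = 490 /M/h)
    catalyst intermediate B → free catalyst + second product (k = 2.00 /h)
    2 starting material → homo dimer (k = 3.70 /M/h)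

At 10.0 d homo dimer holds 78.3% of the starting material charged in oak and 83.2% in ash. The neighbouring flask is oak with 40 mM of second substrate. A halving charge of 8.11 mM and the same ceiling give it 8.34%. At 10 d the neighbouring flask gives 8.73% of target, more than the 3.5% of starting material still there, while catalyst intermediate B, the resting state there, holds 80.8% of the catalyst, more than the free catalyst at 17.6%.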